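## Retrosynthetic overview
1. The enal comes from a (2E)-allylic alcohol. This alcohol arises by 1,4-hydroboration of a 7-isopropenylcyclohex-7-ene diene, where addition across the s-cis diene fixes the tetrasubstituted C2=C7 geometry.
2. C16–C17 is formed by α-selective carbonyl allylation of a ring-bearing (E)-2-methylenal with geranylbarium made from geraniol. C16 is then set to R by oxidation and CBS reduction.
3. The ring enal comes from a trans-fused keto δ-lactone by Weinreb opening and Wittig reaction. The C6 chain is installed by B-alkyl Suzuki coupling and hydroboration–oxidation, with the lactone locking the chair that controls C6.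
4. The keto lactone comes from oxidative cleavage of the enone ring of the methyl carbinol made from (S)-Wieland–Miescher ketone.
5. Ring order: the cyclohexane is bought with 2-methylcyclohexane-1,3-dione. A sacrificial enone ring is formed first (step 2) and cleaved in step 6. A sacrificial δ-lactone ring is formed second (step 7) and opened in step 14.

Assumption: the SMILES is read literally, so the formyl group is cis to ring CH2-8 and the vinylic methyl is cis to C-6 (2E). Iridal numbering is used throughout (C-1 CHO, C-6 ring CH, C-7 ring sp2 C, C-10 carbinol, C-11 quaternary C, C-16 side-chain carbinol).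

## Route

Step 1
Reactants: 1 2-methylcyclohexane-1,3-dione; 2 methyl vinyl ketone
Product: 3 2-methyl-2-(3-oxobutyl)cyclohexane-1,3-dione
Conditions: AcOH (cat.), hydroquinone (cat.), H2O, 75 °C
Reagents that add atoms: methyl vinyl ketone (2), CC(=O)C=C
Why: Michael addition of the acidic 1,3-dione to the enone gives the prochiral triketone cleanly, and no stereocentre is formed yet.

Step 2
Reactants: 3 2-methyl-2-(3-oxobutyl)cyclohexane-1,3-dione
Product: 4 (S)-Wieland–Miescher ketone
Conditions: L-proline (5 mol %), DMSO, rt; recrystallise from Et2O at −20 °C to >99 % ee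
Reagents that add atoms: none
Why: The proline-catalysed intramolecular aldol condensation (Hajos–Parrish–Eder–Sauer–Wiechert reaction) distinguishes the two enantiotopic ring carbonyls and sets C-11 as S.

Step 3
Reactants: 4 (S)-Wieland–Miescher ketone
Product: 5 enone-carbonyl 1,3-dithiolane of 4 (8aS)
Conditions: HSCH2CH2SH (1.05 equiv), p-TsOH (cat.), AcOH, rt
Reagents that add atoms: ethane-1,2-dithiol, SCCS
Why: Chemoselective thioketalisation occurs at the unhindered enone carbonyl, leaving the neopentyl saturated ketone free.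

Step 4
Reactants: 5 enone-carbonyl 1,3-dithiolane of 4
Product: 6 dithiolane tertiary alcohol (OH cis to the angular methyl)
Conditions: MeLi, Et2O, −78 to 0 °C
Reagents that add atoms: methyllithium, [Li]C
Why: In this 1,2-addition MeLi attacks the ketone from the face opposite the angular methyl, which sets C-10 as S with the two methyl groups trans.

Step 5
Reactants: 6 dithiolane tertiary alcohol
Product: 7 (4aS,5S)-5-hydroxy-4a,5-dimethyl-4,4a,5,6,7,8-hexahydronaphthalen-2(3H)-one
Conditions: MeI, CaCO3, MeCN/H2O 4:1, 60 °C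
Reagents that add atoms: water, O
Why: S-alkylative hydrolysis of the dithiolane regenerates the enone under near-neutral conditions that do not affect the tertiary alcohol.

Step 6
Reactants: 7 enone alcohol
Product: 8 3-[(1R,2S)-2-hydroxy-1,2-dimethyl-6-oxocyclohexyl]propanoic acid
Conditions: RuCl3 (2 mol %), NaIO4 (4.5 equiv), EtOAc/MeCN/H2O, 0 °C to rt
Reagents that add atoms: sodium periodate, [Na+].[O-]I(=O)(=O)=O
Why: RuO4-type oxidative cleavage of the enone C=C and of the resulting 1,2-dicarbonyl removes one carbon, and the non-basic medium avoids retro-aldol opening of the β-hydroxy ketone.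

Step 7
Reactants: 8 hydroxy keto acid
Product: 9 (4aR,8aS)-4a,8a-dimethylhexahydro-2H-chromene-2,5(3H)-dione (trans-fused keto lactone)
Conditions: DCC, DMAP (0.3 equiv), CH2Cl2, 0 °C to rt
Reagents that add atoms: none
Why: Steglich lactonisation joins the trans-diequatorial OH and acid chain, which blocks retro-aldol cleavage and locks the chair with both methyl groups axial.

Step 8
Reactants: 9 trans-fused keto lactone
Product: 11 lactone C-6 enol triflate (4aR,8aS), via potassium enolate 10 (not isolated)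
Conditions: KN(SiMe3)2, THF, −78 °C; then PhNTf2, −78 to 0 °C
Reagents that add atoms: N-phenylbis(trifluoromethanesulfonimide), FC(F)(F)S(=O)(=O)N(c1ccccc1)S(=O)(=O)C(F)(F)F
Why: Enolate O-triflation is regiochemically unambiguous because the ketone can enolise only away from the quaternary carbon and is far more acidic than the lactone.

Step 9
Reactants: 11 lactone C-6 enol triflate; 12 allyl tert-butyldimethylsilyl ether
Product: 14 (4aS,8aS)-5-[3-(TBSO)propyl] cyclohexene lactone, via B-alkyl-9-BBN 13 (not isolated)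
Conditions: 12, 9-BBN, THF, rt; then 11, PdCl2(dppf) (5 mol %), AsPh3 (10 mol %), Cs2CO3, DMF/THF/H2O, rt to 50 °C
Reagents that add atoms: allyl TBS ether (12), C=CCO[Si](C)(C)C(C)(C)C
Why: B-alkyl Suzuki–Miyaura coupling installs the complete three-carbon C-3 to C-5 chain on the vinyl triflate under conditions that a hindered lactone tolerates.

Step 10
Reactants: 14 cyclohexene lactone
Product: 16 (4aS,5S,6S,8aS)-6-hydroxy lactone, via monoalkylborane 15 (not isolated)
Conditions: BH3·THF, THF, 0 °C to rt; then H2O2, pH 7 phosphate buffer, 0 °C to rt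
Reagents that add atoms: hydrogen peroxide, OO; borane (boron only in 15), B
Why: Anti-Markovnikov syn hydroboration–oxidation is faster than lactone reduction. Boron adds to C-7 on the face away from the axial C-11 methyl, which places H-6 trans to that methyl.

Step 11
Reactants: 16 hydroxy lactone
Product: 17 (4aS,5S,8aS)-5-[3-(TBSO)propyl]-4a,8a-dimethylhexahydro-2H-chromene-2,6(3H)-dione
Conditions: Dess–Martin periodinane, CH2Cl2, rt; then DBU (0.2 equiv), CH2Cl2, rt
Reagents that add atoms: none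
Why: Dess–Martin oxidation followed by base equilibration secures C-6, because in the locked chair the desired epimer has an equatorial chain while the other suffers a 1,3-diaxial clash with the C-10 methyl.

Step 12
Reactants: 17 keto lactone
Product: 19 lactone C-7 enol triflate (4aS,5S,8aS), via potassium enolate 18 (not isolated)
Conditions: KN(SiMe3)2, THF, −78 °C; then PhNTf2, −78 to 0 °C
Reagents that add atoms: N-phenylbis(trifluoromethanesulfonimide), FC(F)(F)S(=O)(=O)N(c1ccccc1)S(=O)(=O)C(F)(F)F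
Why: Kinetic deprotonation takes the unhindered C-8 methylene, so H-6 is untouched and O-triflation freezes C-6 as a non-epimerisable allylic centre.

Step 13
Reactants: 19 lactone C-7 enol triflate; 20 isopropenylboronic acid pinacol ester
Product: 21 (4aS,5R,8aS)-6-isopropenyl diene lactone
Conditions: PdCl2(dppf) (5 mol %), Cs2CO3, THF/H2O 9:1, 50 °C
Reagents that add atoms: isopropenylboronic acid pinacol ester (20), CC(=C)B1OC(C)(C)C(C)(C)O1
Why: Suzuki–Miyaura coupling of the vinyl triflate introduces C-1, C-2 and C-25 as a robust hydrocarbon diene.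

Step 14
Reactants: 21 diene lactone
Product: 22 3-[(1S,2R,6S)-2-[3-(TBSO)propyl]-6-hydroxy-1,6-dimethyl-3-(prop-1-en-2-yl)cyclohex-3-en-1-yl]-N-methoxy-N-methylpropanamide
Conditions: MeNH(OMe)·HCl, Me3Al, CH2Cl2, 0 °C to rt
Reagents that add atoms: N,O-dimethylhydroxylamine hydrochloride, CNOC.Cl
Why: Weinreb aminolysis opens the lactone and releases the conformational lock, so the C-6 chain can later become axial.

Step 15
Reactants: 22 hydroxy Weinreb amide
Product: 23 C-10 triethylsilyl ether of 22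
Conditions: Et3SiOTf, 2,6-lutidine, CH2Cl2, 0 °C
Reagents that add atoms: triethylsilyl triflate, CC[Si](CC)(CC)OS(=O)(=O)C(F)(F)F
Why: Silylation with the triflate protects even this hindered tertiary alcohol, which prevents relactonisation and removes the only acidic proton.

Step 16
Reactants: 23 silylated Weinreb amide
Product: 24 C-14 aldehyde (1S,2R,6S ring)
Conditions: i-Bu2AlH, THF, −78 °C; aq KNaC4H4O6
Reagents that add atoms: none
Why: Weinreb amide reduction stops at the chelated tetrahedral aluminate and gives the aldehyde on work-up without over-reduction.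

Step 17
Reactants: 24 C-14 aldehyde; 25 2-(triphenylphosphoranylidene)propanal
Product: 26 (2E)-5-[(1S,2R,6S)-2-[3-(TBSO)propyl]-1,6-dimethyl-3-(prop-1-en-2-yl)-6-(triethylsilyloxy)cyclohex-3-en-1-yl]-2-methylpent-2-enal
Conditions: toluene, 90 °C
Reagents that add atoms: 2-(triphenylphosphoranylidene)propanal (25), CC(C=O)=P(c1ccccc1)(c1ccccc1)c1ccccc1
Why: The Wittig reaction of the stabilised formyl ylide gives the (14E)-trisubstituted enal directly with high E selectivity.

Step 18
Reactants: 27 geraniol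
Product: 28 geranyl chloride (E)
Conditions: PPh3, CCl4, reflux
Reagents that add atoms: carbon tetrachloride, ClC(Cl)(Cl)Cl
Why: The Appel reaction replaces the primary allylic OH by SN2 without allylic transposition or E/Z loss.

Step 19
Reactants: 26 ring enal; 28 geranyl chloride
Product: 30 C-16 carbinol (16RS; 6R,10S,11S; 14E,18E), via geranylbarium chloride 29 (not isolated)
Conditions: Li, biphenyl, THF, rt; BaI2, THF, rt; 28, −78 °C; then 26, THF, −78 °C; aq NH4Cl
Reagents that add atoms: geranyl chloride (28), CC(C)=CCC/C(C)=C/CCl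
Why: In this carbonyl allylation the allylbarium reagent adds 1,2 to the enal through its α-carbon with retention of the E alkene, forming C16–C17 and the linear skeleton.

Step 20
Reactants: 30 C-16 carbinol
Product: 31 C-16 ketone (14E,18E)
Conditions: Dess–Martin periodinane, NaHCO3, CH2Cl2, 0 °C
Reagents that add atoms: none
Why: Buffered Dess–Martin oxidation converts both C-16 epimers into one enone without moving the β,γ-alkene into conjugation.

Step 21
Reactants: 31 C-16 ketone
Product: 32 (16R)-allylic alcohol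
Conditions: (S)-2-methyl-CBS-oxazaborolidine (0.3 equiv), catecholborane, toluene, −78 °C
Reagents that add atoms: none
Why: In the Corey–Bakshi–Shibata reduction the 1-methylalkenyl group acts as the large substituent, so the (S)-catalyst delivers hydride to give 16R, and catecholborane does not touch the alkenes at this temperature.

Step 22
Reactants: 32 (16R)-allylic alcohol
Product: 33 (16R)-tert-butyldimethylsilyl ether
Conditions: t-BuMe2SiOTf, 2,6-lutidine, CH2Cl2, −78 °C
Reagents that add atoms: tert-butyldimethylsilyl triflate, CC(C)(C)[Si](C)(C)OS(=O)(=O)C(F)(F)F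
Why: Silylation masks the secondary allylic alcohol so that only C-1 is oxidised later.

Step 23
Reactants: 33 tris-silylated diene
Product: 35 (2E)-C-1 allylic alcohol, via allyl boronate 34 (not isolated)
Conditions: Ni(cod)2 (5 mol %), PCy3 (5 mol %), pinacolborane, toluene, rt; then H2O2, NaOH, THF, 0 °C
Reagents that add atoms: hydrogen peroxide, OO; pinacolborane (boron and pinacolate only in 34), [H]B1OC(C)(C)C(C)(C)O1
Why: Nickel-catalysed 1,4-hydroboration adds H to C-8 and boron to C-1 of the s-cis-bound diene, so C-1 and C-8 end up cis (2E), the isolated alkenes are untouched, and oxidation retains the geometry.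

Step 24
Reactants: 35 (2E)-allylic alcohol
Product: 36 tris-silylated (2E)-enal
Conditions: MnO2, CH2Cl2, rt
Reagents that add atoms: none
Why: Neutral MnO2 oxidation of the only free (allylic) alcohol gives the enal without E/Z isomerisation.

Step 25
Reactants: 36 tris-silylated enal
Product: 37 target CNP0139451.3
Conditions: HF·pyridine, pyridine, THF, 0 °C to rt
Reagents that add atoms: none
Why: Buffered fluoride desilylation removes all three silyl ethers without base-induced dienolate formation, so no stereocentre or alkene is disturbed.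

## Compound list
1 | 2-methylcyclohexane-1,3-dione | CC1C(=O)CCCC1=O | starting material
2 | methyl vinyl ketone | CC(=O)C=C | starting material
3 | 2-methyl-2-(3-oxobutyl)cyclohexane-1,3-dione | CC(=O)CCC1(C)C(=O)CCCC1=O | intermediate
4 | (S)-Wieland–Miescher ketone, (8aS)-8a-methyl-3,4,8,8a-tetrahydronaphthalene-1,6(2H,7H)-dione | O=C1CC[C@@]2(C)C(=C1)CCCC2=O | intermediate
5 | 1,3-dithiolane of the enone carbonyl of 4 (8aS) | S1CCSC12CC[C@@]3(C)C(=C2)CCCC3=O | intermediate
6 | 1,3-dithiolane of 7, tertiary alcohol with OH cis to the angular methyl (4aS,5S in the numbering of 7) | S1CCSC12CC[C@@]3(C)C(=C2)CCC[C@]3(C)O | intermediate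
7 | (4aS,5S)-5-hydroxy-4a,5-dimethyl-4,4a,5,6,7,8-hexahydronaphthalen-2(3H)-one | O=C1CC[C@@]2(C)C(=C1)CCC[C@]2(C)O | intermediate
8 | 3-[(1R,2S)-2-hydroxy-1,2-dimethyl-6-oxocyclohexyl]propanoic acid | OC(=O)CC[C@@]1(C)C(=O)CCC[C@]1(C)O | intermediate
9 | (4aR,8aS)-4a,8a-dimethylhexahydro-2H-chromene-2,5(3H)-dione, trans-fused | O=C1CC[C@@]2(C)C(=O)CCC[C@]2(C)O1 | intermediate
10 | potassium enolate of 9 | [K+].O=C1CC[C@@]2(C)C([O-])=CCC[C@]2(C)O1 | intermediate
11 | (4aR,8aS)-4a,8a-dimethyl-2-oxo-3,4,4a,7,8,8a-hexahydro-2H-chromen-5-yl triflate | O=C1CC[C@@]2(C)C(OS(=O)(=O)C(F)(F)F)=CCC[C@]2(C)O1 | intermediate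
12 | allyl tert-butyldimethylsilyl ether | C=CCO[Si](C)(C)C(C)(C)C | starting material
13 | B-[3-(tert-butyldimethylsilyloxy)propyl]-9-BBN | CC(C)(C)[Si](C)(C)OCCCB1C2CCCC1CCC2 | intermediate
14 | (4aS,8aS)-5-[3-(TBSO)propyl]-4a,8a-dimethyl-3,4,4a,7,8,8a-hexahydro-2H-chromen-2-one | O=C1CC[C@@]2(C)C(CCCO[Si](C)(C)C(C)(C)C)=CCC[C@]2(C)O1 | intermediate
15 | C-7 monoalkylborane, boron and H-6 cis, both trans to the C-11 methyl | O=C1CC[C@@]2(C)[C@H](CCCO[Si](C)(C)C(C)(C)C)[C@@H](B)CC[C@]2(C)O1 | intermediate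
16 | (4aS,5S,6S,8aS)-5-[3-(TBSO)propyl]-6-hydroxy-4a,8a-dimethyloctahydro-2H-chromen-2-one | O=C1CC[C@@]2(C)[C@H](CCCO[Si](C)(C)C(C)(C)C)[C@@H](O)CC[C@]2(C)O1 | intermediate
17 | (4aS,5S,8aS)-5-[3-(TBSO)propyl]-4a,8a-dimethylhexahydro-2H-chromene-2,6(3H)-dione | O=C1CC[C@@]2(C)[C@H](CCCO[Si](C)(C)C(C)(C)C)C(=O)CC[C@]2(C)O1 | intermediate
18 | potassium C-7/C-8 enolate of 17 | [K+].O=C1CC[C@@]2(C)[C@H](CCCO[Si](C)(C)C(C)(C)C)C([O-])=CC[C@]2(C)O1 | intermediate
19 | (4aS,5S,8aS)-5-[3-(TBSO)propyl]-4a,8a-dimethyl-2-oxo-3,4,4a,5,8,8a-hexahydro-2H-chromen-6-yl triflate | O=C1CC[C@@]2(C)[C@H](CCCO[Si](C)(C)C(C)(C)C)C(OS(=O)(=O)C(F)(F)F)=CC[C@]2(C)O1 | intermediate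
20 | isopropenylboronic acid pinacol ester | CC(=C)B1OC(C)(C)C(C)(C)O1 | starting material
21 | (4aS,5R,8aS)-5-[3-(TBSO)propyl]-4a,8a-dimethyl-6-(prop-1-en-2-yl)-3,4,4a,5,8,8a-hexahydro-2H-chromen-2-one | O=C1CC[C@@]2(C)[C@H](CCCO[Si](C)(C)C(C)(C)C)C(C(C)=C)=CC[C@]2(C)O1 | intermediate
22 | 3-[(1S,2R,6S)-2-[3-(TBSO)propyl]-6-hydroxy-1,6-dimethyl-3-(prop-1-en-2-yl)cyclohex-3-en-1-yl]-N-methoxy-N-methylpropanamide | CON(C)C(=O)CC[C@@]1(C)[C@H](CCCO[Si](C)(C)C(C)(C)C)C(C(C)=C)=CC[C@]1(C)O | intermediate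
23 | C-10 triethylsilyl ether of 22 (1S,2R,6S) | CON(C)C(=O)CC[C@@]1(C)[C@H](CCCO[Si](C)(C)C(C)(C)C)C(C(C)=C)=CC[C@]1(C)O[Si](CC)(CC)CC | intermediate
24 | 3-[(1S,2R,6S)-2-[3-(TBSO)propyl]-1,6-dimethyl-3-(prop-1-en-2-yl)-6-(triethylsilyloxy)cyclohex-3-en-1-yl]propanal | O=CCC[C@@]1(C)[C@H](CCCO[Si](C)(C)C(C)(C)C)C(C(C)=C)=CC[C@]1(C)O[Si](CC)(CC)CC | intermediate
25 | 2-(triphenylphosphoranylidene)propanal | CC(C=O)=P(c1ccccc1)(c1ccccc1)c1ccccc1 | starting material
26 | (2E)-5-[(1S,2R,6S)-2-[3-(TBSO)propyl]-1,6-dimethyl-3-(prop-1-en-2-yl)-6-(triethylsilyloxy)cyclohex-3-en-1-yl]-2-methylpent-2-enal | O=C/C(C)=C/CC[C@@]1(C)[C@H](CCCO[Si](C)(C)C(C)(C)C)C(C(C)=C)=CC[C@]1(C)O[Si](CC)(CC)CC | intermediate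
27 | geraniol | CC(C)=CCC/C(C)=C/CO | starting material
28 | geranyl chloride (E) | CC(C)=CCC/C(C)=C/CCl | intermediate
29 | geranylbarium chloride (E) | CC(C)=CCC/C(C)=C/C[Ba]Cl | intermediate
30 | C-16 carbinol, 16RS mixture (6R,10S,11S; 14E,18E), ring diene intact | CC(C)=CCC/C(C)=C/CC(O)/C(C)=C/CC[C@@]1(C)[C@H](CCCO[Si](C)(C)C(C)(C)C)C(C(C)=C)=CC[C@]1(C)O[Si](CC)(CC)CC | intermediate
31 | C-16 ketone (6R,10S,11S; 14E,18E) | CC(C)=CCC/C(C)=C/CC(=O)/C(C)=C/CC[C@@]1(C)[C@H](CCCO[Si](C)(C)C(C)(C)C)C(C(C)=C)=CC[C@]1(C)O[Si](CC)(CC)CC | intermediate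
32 | (16R)-allylic alcohol (6R,10S,11S,16R; 14E,18E) | CC(C)=CCC/C(C)=C/C[C@@H](O)/C(C)=C/CC[C@@]1(C)[C@H](CCCO[Si](C)(C)C(C)(C)C)C(C(C)=C)=CC[C@]1(C)O[Si](CC)(CC)CC | intermediate
33 | (16R)-TBS ether of 32 | CC(C)=CCC/C(C)=C/C[C@@H](O[Si](C)(C)C(C)(C)C)/C(C)=C/CC[C@@]1(C)[C@H](CCCO[Si](C)(C)C(C)(C)C)C(C(C)=C)=CC[C@]1(C)O[Si](CC)(CC)CC | intermediate
34 | (2E)-C-1 allyl pinacol boronate, CH2B cis to C-8 | CC(C)=CCC/C(C)=C/C[C@@H](O[Si](C)(C)C(C)(C)C)/C(C)=C/CC[C@@]1(C)[C@H](CCCO[Si](C)(C)C(C)(C)C)/C(=C(\C)CB2OC(C)(C)C(C)(C)O2)CC[C@]1(C)O[Si](CC)(CC)CC | intermediate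
35 | (2E)-C-1 allylic alcohol (6R,10S,11S,16R) | CC(C)=CCC/C(C)=C/C[C@@H](O[Si](C)(C)C(C)(C)C)/C(C)=C/CC[C@@]1(C)[C@H](CCCO[Si](C)(C)C(C)(C)C)/C(=C(\C)CO)CC[C@]1(C)O[Si](CC)(CC)CC | intermediate
36 | tris-silylated (2E)-enal (6R,10S,11S,16R) | CC(C)=CCC/C(C)=C/C[C@@H](O[Si](C)(C)C(C)(C)C)/C(C)=C/CC[C@@]1(C)[C@H](CCCO[Si](C)(C)C(C)(C)C)/C(=C(\C)C=O)CC[C@]1(C)O[Si](CC)(CC)CC | intermediate
37 | (2E)-2-[(2R,3S,4S)-4-hydroxy-3-[(3E,5R,7E)-5-hydroxy-4,8,12-trimethyltrideca-3,7,11-trien-1-yl]-2-(3-hydroxypropyl)-3,4-dimethylcyclohexylidene]propanal | CC(C)=CCC/C(C)=C/C[C@@H](O)/C(C)=C/CC[C@@]1(C)[C@H](CCCO)/C(=C(\C)C=O)CC[C@]1(C)O | target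

## Step count and risks
Total step count: 25.
Longest linear sequence: 24 steps (steps 1–17 and 19–25).

**Step 23 is the most likely to fail.** The diene is 1,2,3-trisubstituted. It can bind to zerovalent nickel in the s-cis form only when the C-6 chain is axial, so the catalyst may stall or give 1,2-addition.

The fallback sets out from 33 and replaces catalyst control by conjugation and separation.
- 9-BBN adds selectively to the 1,1-disubstituted alkene of 33 to give the B-alkyl-9-BBN adduct F1.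
- H2O2/NaOH turns it into the β,γ-unsaturated primary alcohol F2.
- Dess–Martin oxidation then gives the β,γ-unsaturated aldehyde F3.
- DBU in CH2Cl2 moves the ring alkene into conjugation and gives 36 together with its (2Z)-isomer F4.
- The two are separated by silica HPLC, and F4 is re-equilibrated with DBU and recycled.

The route is rejoined at 36.

**Step 19 is the second most likely to fail.** Active barium is demanding to prepare, some γ-adduct may form, and C-16 is not controlled in the coupling itself.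

The fallback sets out from 26 and builds the chain through a vinylogous aldol reaction.
- Ethyl tiglate is converted with LiN(i-Pr)2 and t-BuMe2SiCl into the silyl dienolate F5.
- A SiCl4-promoted vinylogous Mukaiyama aldol reaction of F5 with 26 at −78 °C gives the (16R,18E)-δ-hydroxy enoate F6 directly. It is catalysed by the antipode of a binaphthyldiamine bisphosphoramide that delivers 16R.
- t-BuMe2SiOTf gives the silyl ether F7.
- i-Bu2AlH gives the C-20 allylic alcohol F8.
- CBr4/PPh3 gives the allylic bromide F9.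
- Prenyl phenyl sulfone F10 is made from prenyl bromide and PhSO2Na. It is lithiated with n-BuLi and alkylated with F9 to give the C-21 sulfone F11.
- PdCl2(dppp)/LiEt3BH removes the sulfonyl group.

The route is rejoined at 33, which makes steps 19–22 unnecessary.

**Step 10 is the third most likely to fail.** The trisubstituted alkene sits next to the quaternary carbon, so hydroboration may be slow enough for lactone reduction to compete.

The fallback sets out from 14 and reaches the ketone by oxidation followed by reductive deoxygenation.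
- OsO4 (cat.)/NMO gives the cis-6,7-diol F12. The face of attack is irrelevant because both new centres are erased later.
- Dess–Martin oxidation gives the tertiary α-ketol F13.
- SmI2 in THF/MeOH removes the α-hydroxyl group.
- DBU equilibration in the locked chair places the chain equatorial.

The route is rejoined at 17.

## Further compounds
F1 | step 23 | B-alkyl-9-BBN adduct of the isopropenyl group of 33 | CC(C)=CCC/C(C)=C/C[C@@H](O[Si](C)(C)C(C)(C)C)/C(C)=C/CC[C@@]1(C)[C@H](CCCO[Si](C)(C)C(C)(C)C)C(C(C)CB2C3CCCC2CCC3)=CC[C@]1(C)O[Si](CC)(CC)CC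
F2 | step 23 | β,γ-unsaturated primary alcohol (C-2 epimers) | CC(C)=CCC/C(C)=C/C[C@@H](O[Si](C)(C)C(C)(C)C)/C(C)=C/CC[C@@]1(C)[C@H](CCCO[Si](C)(C)C(C)(C)C)C(C(C)CO)=CC[C@]1(C)O[Si](CC)(CC)CC
F3 | step 23 | β,γ-unsaturated aldehyde (C-2 epimers) | CC(C)=CCC/C(C)=C/C[C@@H](O[Si](C)(C)C(C)(C)C)/C(C)=C/CC[C@@]1(C)[C@H](CCCO[Si](C)(C)C(C)(C)C)C(C(C)C=O)=CC[C@]1(C)O[Si](CC)(CC)CC
F4 | step 23 | (2Z)-isomer of 36 | CC(C)=CCC/C(C)=C/C[C@@H](O[Si](C)(C)C(C)(C)C)/C(C)=C/CC[C@@]1(C)[C@H](CCCO[Si](C)(C)C(C)(C)C)/C(=C(/C)C=O)CC[C@]1(C)O[Si](CC)(CC)CC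
F5 | step 19 | 1-ethoxy-1-(tert-butyldimethylsilyloxy)-2-methylbuta-1,3-diene | C=CC(C)=C(OCC)O[Si](C)(C)C(C)(C)C
F6 | step 19 | (16R,18E)-δ-hydroxy enoate | CCOC(=O)/C(C)=C/C[C@@H](O)/C(C)=C/CC[C@@]1(C)[C@H](CCCO[Si](C)(C)C(C)(C)C)C(C(C)=C)=CC[C@]1(C)O[Si](CC)(CC)CC
F7 | step 19 | (16R)-TBS ether of F6 | CCOC(=O)/C(C)=C/C[C@@H](O[Si](C)(C)C(C)(C)C)/C(C)=C/CC[C@@]1(C)[C@H](CCCO[Si](C)(C)C(C)(C)C)C(C(C)=C)=CC[C@]1(C)O[Si](CC)(CC)CC
F8 | step 19 | C-20 allylic alcohol (18E) | OC/C(C)=C/C[C@@H](O[Si](C)(C)C(C)(C)C)/C(C)=C/CC[C@@]1(C)[C@H](CCCO[Si](C)(C)C(C)(C)C)C(C(C)=C)=CC[C@]1(C)O[Si](CC)(CC)CC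
F9 | step 19 | C-20 allylic bromide (18E) | BrC/C(C)=C/C[C@@H](O[Si](C)(C)C(C)(C)C)/C(C)=C/CC[C@@]1(C)[C@H](CCCO[Si](C)(C)C(C)(C)C)C(C(C)=C)=CC[C@]1(C)O[Si](CC)(CC)CC
F10 | step 19 | prenyl phenyl sulfone | CC(C)=CCS(=O)(=O)c1ccccc1
F11 | step 19 | C-21 phenyl sulfone (C-21 epimers) | CC(C)=CC(S(=O)(=O)c1ccccc1)C/C(C)=C/C[C@@H](O[Si](C)(C)C(C)(C)C)/C(C)=C/CC[C@@]1(C)[C@H](CCCO[Si](C)(C)C(C)(C)C)C(C(C)=C)=CC[C@]1(C)O[Si](CC)(CC)CC
F12 | step 10 | cis-6,7-diol lactone | O=C1CC[C@@]2(C)C(O)(CCCO[Si](C)(C)C(C)(C)C)C(O)CC[C@]2(C)O1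
F13 | step 10 | 6-hydroxy-7-keto lactone | O=C1CC[C@@]2(C)C(O)(CCCO[Si](C)(C)C(C)(C)C)C(=O)CC[C@]2(C)O1
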